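Cedar is the run to read first: Monday's has the same charge and the same time.

| flask | starting material | free catalyst | remark | time |
|---|---|---|---|---|
| cedar | 0.20 M | 0.40 mM | run made earlier |  |
| ash | 0.28 M | 0.40 mM | run made earlier |  |
| oak | 0.44 M | 0.40 mM | run made earlier |  |
| Monday's | 0.20 M | 0.40 mM | everything together in a closed stirred flask, run for 25 min | 25 min |
| Tuesday's | 0.20 M | 0.40 mM | a single well-mixed tank run continuously and read at steady state, 25 min in it on average |  |
| Wednesday's | 0.20 M (fed, over 20.0 min) | 0.40 mM | a stirred flask in which starting material is dosed at a steady rate over 20.0 min without added volume, worked up at 25 min | 25 min |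

| run | time / min | target / % | side product / % |
|---|---|---|---|
| cedar | 1.50 | 6 | 0 |
| cedar | 5.00 | 11 | 1 |
| cedar | 8.00 | 18 | 0 |
| cedar | 15.0 | 28 | 3 |
| cedar | 20.0 | 32 | 4 |
| cedar | 25.0 | 35 | 5 |
| ash | 2.00 | 5 | 0 |
| ash | 3.00 | 5 | 0 |
| ash | 6.00 | 13 | 2 |
| ash | 10.0 | 18 | 6 |
| ash | 15.0 | 26 | 5 |
| ash | 25.0 | 35 | 8 |
| oak | 2.00 | 3 | 0 |
| oak | 3.00 | 8 | 2 |
| oak | 6.00 | 13 | 6 |
| oak | 10.0 | 18 | 3 |
| oak | 15.0 | 27 | 8 |
| oak | 25.0 | 35 | 7 |

(each reading ± 1.5 percentage points)

1. the set-up with the highest share of target in all that became target or side product, at the outlet or at the end ("none" if the first two lie within 2 percentage points) (Monday's / Tuesday's / Wednesday's / none)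
2. share of target in all that became target or side product, at the outlet or at the end, Monday's
3. share of target in all that became target or side product, at the outlet or at the end, Tuesday's
4. share of target in all that became target or side product, at the outlet or at the end, Wednesday's

- in percentages every species weighs as the starting material in it: one side product counts as two
- the stated concentrations are those of everything mixed, before any reaction; amounts are the same in each set-up
- on the list of suspects stand: free catalyst -> spent catalyst B; 2 free catalyst -> spent catalyst A; free catalyst + intermediate -> free catalyst + target; starting material + target -> side product; starting material -> intermediate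
- the feed brings no volume worth counting
- the earlier runs were made in a closed, stirred flask

Keep one quantity, side per target: side product standing per unit of target, 0.143 as read at the end of cedar. The share asked for, the selectivity, is one over one plus this quantity, here 87.5%, so a set-up that loses target must lose side product in step to hold that share.

Now solve two extreme flasks. In the first, starting material → intermediate is the rate-limiting step, so the target rate follows the material not yet target or side product, 64.0% of the charge at 20.0 min. In the second, starting material turns to intermediate within the first minutes and intermediate waits on a fading catalyst, so the rate falls with the catalyst. Cedar made 18% in its first 8.00 min, then 7 percentage points from 15.0 min to 25.0 min. As read, the late rate is 0.311 of the early one, lower than the first extreme allows, so I place the flask nearer the second.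

Go round once more with that answer. Wednesday's free catalyst is in the flask from the start, while the dose reaches its midpoint at 10.0 min, and cedar added 17 points after 8.00 min, so I expect about that much target on Wednesday. Holding cedar's share on Wednesday would then allow 2.4 points of side product, and Wednesday's late starting material meets target already made, so I doubt it. Tuesday's tank keeps starting material beside target throughout. My order puts Monday's first.

The forecast says Wednesday's, with 88.5% for Monday's, 85.5% for Tuesday's and 93% for Wednesday's: “starting material overlaps target less”.

The flask gives Monday's, with 89.8% for Monday's, 71.3% for Tuesday's and 83.8% for Wednesday's.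

free catalyst → spent catalyst B (k = 2.20 × 10⁻⁴ min⁻¹); 2 free catalyst → spent catalyst A (k = 620 M⁻¹ min⁻¹); free catalyst + intermediate → free catalyst + target (k = 390 M⁻¹ min⁻¹); starting material + target → side product (k = 0.280 M⁻¹ min⁻¹); starting material → intermediate (k = 0.220 min⁻¹) Wednesday's ended with 15.1% of target against 36.1% on Monday's. Reckoned from each share, side per target is 0.114 on Monday's. Against the 0.143 read from cedar, Wednesday's stands higher at 0.193, and Tuesday's stands higher at 0.403.

The earlier runs and the new flask are simulated for an exercise, noise included.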